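The 2H-chromene is cut at the two bonds that tie its pyran ring to the benzene ring, C4–C4a and O1–C8a, which end on neighbouring aromatic carbons. A 1-bromo-2-chloroarene can therefore be annulated in one palladium-catalysed operation with a three-carbon cis-alkenylboron unit whose tertiary oxygen already sits on the C2 stereocentre: Suzuki–Miyaura coupling at C–Br, then aryl etherification at C–Cl, so the O1–C2 bond stays intact throughout. The boron partner is a cyclic 1,2-oxaborol-2(5H)-ol made from geranyl acetate with Sharpless control of C2; the butenolide is then grown from the C5' terminus by auxiliary-controlled glycolate alkylation and Still–Gennari olefination.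

Key step: step 10

Remarks on the chemistry:
- Read from its SMILES, the target is (S) at chromene C2 and (R) at butenolide C5; every structure below is drawn for that enantiomer.
- Locants: chromene O1, C2 to C8a; side chain C1' to C5' counted from C2.
- Partners 11 and 14 and chromene 16 map atom for atom onto the target (C–Br becomes C4a, C–Cl becomes C8a).
- The C5' oxygen is carried as an acid-labile alkyl TBS ether and the phenol as a fluoride-labile aryl TIPS ether, so each can be removed without the other.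
- Phosphonate 28 is racemic at its phosphorus-bearing carbon, which becomes sp2 in step 18.

**Route**

Step 1
Reactants: 1 geranyl acetate
Product: 2 (2E,6E)-8-hydroxy-3,7-dimethylocta-2,6-dien-1-yl acetate
Conditions: SeO2 (0.1 equiv), t-BuOOH (70% aq., 3 equiv), salicylic acid (0.1 equiv), CH2Cl2, rt
Reagents that add atoms: tert-butyl hydroperoxide, CC(C)(C)OO (oxygen relayed by selenium dioxide, O=[Se]=O)
Why: Riley allylic oxidation (ene reaction, then 2,3-sigmatropic shift) should hydroxylate the (E)-methyl group of the electron-rich terminal alkene, the alkene next to the acetate being deactivated.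

Step 2
Reactants: 2 (2E,6E)-8-hydroxy-3,7-dimethylocta-2,6-dien-1-yl acetate
Product: 3 (2E,6E)-8-[(tert-butyldimethylsilyl)oxy]-3,7-dimethylocta-2,6-dien-1-yl acetate
Conditions: TBSCl, imidazole, DMF, 0 °C to rt
Reagents that add atoms: tert-butyldimethylsilyl chloride, CC(C)(C)[Si](C)(C)Cl
Why: Imidazole-promoted silylation of an unhindered primary alcohol is routine and leaves the acetate untouched.

Step 3
Reactants: 3 (2E,6E)-8-[(tert-butyldimethylsilyl)oxy]-3,7-dimethylocta-2,6-dien-1-yl acetate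
Product: 4 (2E,6E)-8-[(tert-butyldimethylsilyl)oxy]-3,7-dimethylocta-2,6-dien-1-ol
Conditions: K2CO3 (0.2 equiv), MeOH, rt
Reagents that add atoms: none
Why: Base-catalysed transesterification with methanol removes the acetate while the alkyl TBS ether is stable to carbonate.

Step 4
Reactants: 4 (2E,6E)-8-[(tert-butyldimethylsilyl)oxy]-3,7-dimethylocta-2,6-dien-1-ol
Product: 5 [(2S,3S)-3-{(3E)-5-[(tert-butyldimethylsilyl)oxy]-4-methylpent-3-en-1-yl}-3-methyloxiran-2-yl]methanol
Conditions: Ti(OiPr)4 (10 mol %), L-(+)-diethyl tartrate (12 mol %), t-BuOOH (anhydrous, 2 equiv), 4 Å MS, CH2Cl2, −20 °C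
Reagents that add atoms: tert-butyl hydroperoxide, CC(C)(C)OO
Why: Sharpless asymmetric epoxidation of the free allylic alcohol with L-(+)-tartrate should give the (2S,3S)-epoxide as it does for geraniol, which sets the future chromene C2, while the other alkene, lacking a free hydroxyl, is not epoxidised.

Step 5
Reactants: 5 [(2S,3S)-3-{(3E)-5-[(tert-butyldimethylsilyl)oxy]-4-methylpent-3-en-1-yl}-3-methyloxiran-2-yl]methanol
Product: 6 tert-butyl{[(2E)-5-[(2S,3R)-3-(chloromethyl)-2-methyloxiran-2-yl]-2-methylpent-2-en-1-yl]oxy}dimethylsilane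
Conditions: PPh3, CCl4, NaHCO3 (0.2 equiv), reflux
Reagents that add atoms: tetrachloromethane, ClC(Cl)(Cl)Cl
Why: The Appel reaction converts the primary alcohol into the chloride under neutral conditions that spare the epoxide; no bond at a stereocentre is touched, and the descriptor of the CH carbon changes only through CIP priority.

Step 6
Reactants: 6 tert-butyl{[(2E)-5-[(2S,3R)-3-(chloromethyl)-2-methyloxiran-2-yl]-2-methylpent-2-en-1-yl]oxy}dimethylsilane
Product: 7 (3S,6E)-8-[(tert-butyldimethylsilyl)oxy]-3,7-dimethyloct-6-en-1-yn-3-ol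
Conditions: n-BuLi (3.3 equiv), THF, −40 °C; aq. NH4Cl
Reagents that add atoms: none
Why: Base-induced fragmentation of a 2,3-epoxy chloride (epoxide opening by β-elimination, then loss of HCl) should give the terminal tertiary propargylic alcohol with retention, because the C–O bond at the quaternary carbon is never broken.

Step 7
Reactants: 7 (3S,6E)-8-[(tert-butyldimethylsilyl)oxy]-3,7-dimethyloct-6-en-1-yn-3-ol; 8 pinacolborane
Product: 11 (5S)-5-{(3E)-5-[(tert-butyldimethylsilyl)oxy]-4-methylpent-3-en-1-yl}-5-methyl-1,2-oxaborol-2(5H)-ol, via trimethylsilyl ether 9 (not isolated), via Z-alkenyl pinacol boronate 10 (not isolated)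
Conditions: TMSCl (1.1 equiv), Et3N (3 equiv), cyclohexane, rt, filter; [Rh(cod)Cl]2 (1.5 mol %), P(iPr)3 (6 mol %), 8 (0.9 equiv), rt; then NaIO4, AcOH, THF/H2O, rt
Reagents that add atoms: water, O (the B–OH oxygen; boron comes from reactant 8)
Why: Temporary O-silylation masks the hydroxyl, the rhodium-catalysed formal trans-hydroboration of the terminal alkyne (through a rhodium vinylidene, alkyne kept in slight excess against Z-to-E isomerisation) places boron on the terminal carbon cis to the carbinol, and the acidic periodate work-up removes the silyl group and the pinacol so that the cis hydroxyl closes the five-membered boronic half-ester.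

Step 8
Reactants: 12 3-bromo-5-methylphenol
Product: 13 3-bromo-4-chloro-5-methylphenol
Conditions: SO2Cl2 (1.05 equiv), Ph2S (cat.), AlCl3 (cat.), CH2Cl2, 0 °C to rt
Reagents that add atoms: sulfuryl chloride, O=S(=O)(Cl)Cl
Why: Electrophilic aromatic chlorination under sulfide and Lewis acid catalysis is para-selective for phenols, and the para position is further activated by the ortho methyl group, as in the chlorination of 3,5-dimethylphenol.

Step 9
Reactants: 13 3-bromo-4-chloro-5-methylphenol
Product: 14 (3-bromo-4-chloro-5-methylphenoxy)triisopropylsilane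
Conditions: TIPSCl, imidazole, DMF, rt
Reagents that add atoms: triisopropylsilyl chloride, CC(C)[Si](Cl)(C(C)C)C(C)C
Why: Silylation of a phenol with no ortho substituent is routine, and the bulky aryl TIPS ether should withstand phosphate base at elevated temperature.

Step 10
Reactants: 11 (5S)-5-{(3E)-5-[(tert-butyldimethylsilyl)oxy]-4-methylpent-3-en-1-yl}-5-methyl-1,2-oxaborol-2(5H)-ol; 14 (3-bromo-4-chloro-5-methylphenoxy)triisopropylsilane
Product: 16 tert-butyl{[(2E)-5-{(2S)-2,8-dimethyl-6-[(triisopropylsilyl)oxy]-2H-chromen-2-yl}-2-methylpent-2-en-1-yl]oxy}dimethylsilane, via Z-styrenyl carbinol 15 (not isolated)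
Conditions: Pd(OAc)2 (5 mol %), tBuXPhos (10 mol %), K3PO4 (3 equiv), H2O (5 equiv), toluene, 60 °C then 100 °C
Reagents that add atoms: none
Why: Zerovalent palladium, formed from Pd(OAc)2 and the phosphine, inserts into the weaker C–Br bond of 14, the base-activated oxaborolol transfers its alkenyl carbon with retention, and reductive elimination forms C4–C4a as a cis alkene while freeing the tertiary hydroxyl beside the aryl chloride (15). At the higher temperature the same catalyst inserts into C–Cl, the alkoxide binds palladium to give a seven-membered oxapalladacycle, and C–O reductive elimination forms O1–C8a. The closest known reaction types are the Suzuki–Miyaura coupling of cyclic alkenylboronic half-esters and the palladium-catalysed intramolecular etherification of aryl halides with tertiary alcohols under bulky dialkylbiarylphosphine ligands, here run back to back in one flask. The pyran ring closes by intramolecular aryl C–O coupling, formally a 6-exo attack of the alkoxide oxygen on the ipso carbon, which is possible only because the five-membered boracycle fixed the Z geometry. No stereocentre is created, and C2 keeps the configuration set in step 4 because none of its bonds is broken. The step needs bromide-before-chloride site selectivity, secured by the difference in bond strength and the cooler first stage, and freedom from β-hydride elimination, secured by the tertiary alkoxide having no carbinol hydrogen.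

Step 11
Reactants: 16 tert-butyl{[(2E)-5-{(2S)-2,8-dimethyl-6-[(triisopropylsilyl)oxy]-2H-chromen-2-yl}-2-methylpent-2-en-1-yl]oxy}dimethylsilane
Product: 17 (2E)-5-{(2S)-2,8-dimethyl-6-[(triisopropylsilyl)oxy]-2H-chromen-2-yl}-2-methylpent-2-en-1-ol
Conditions: CSA (0.1 equiv), MeOH/CH2Cl2 (1:1), 0 °C
Reagents that add atoms: none
Why: Acid-catalysed methanolysis cleaves a primary alkyl TBS ether far faster than an aryl TIPS ether, which is stable to mild acid.

Step 12
Reactants: 17 (2E)-5-{(2S)-2,8-dimethyl-6-[(triisopropylsilyl)oxy]-2H-chromen-2-yl}-2-methylpent-2-en-1-ol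
Product: 18 {[(2S)-2-[(3E)-5-iodo-4-methylpent-3-en-1-yl]-2,8-dimethyl-2H-chromen-6-yl]oxy}triisopropylsilane
Conditions: PPh3, I2, imidazole, CH2Cl2, 0 °C, dark; used at once
Reagents that add atoms: iodine, II
Why: Appel-type iodination proceeds by SN2 displacement at the primary allylic carbon, so the E alkene is kept and imidazole buffers the acid formed.

Step 13
Reactants: 19 (S)-4-benzyl-1,3-oxazolidin-2-one; 20 [(tert-butyldimethylsilyl)oxy]acetic acid
Product: 22 (4S)-4-benzyl-3-{[(tert-butyldimethylsilyl)oxy]acetyl}-1,3-oxazolidin-2-one, via mixed pivalic anhydride 21 (not isolated)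
Conditions: PivCl, Et3N, THF, −20 °C; then 19, LiCl, rt
Reagents that add atoms: none
Why: N-acylation of the oxazolidinone through a mixed pivalic anhydride is regioselective because the hindered pivaloyl carbonyl is not attacked.

Step 14
Reactants: 18 {[(2S)-2-[(3E)-5-iodo-4-methylpent-3-en-1-yl]-2,8-dimethyl-2H-chromen-6-yl]oxy}triisopropylsilane; 22 (4S)-4-benzyl-3-{[(tert-butyldimethylsilyl)oxy]acetyl}-1,3-oxazolidin-2-one
Product: 23 (4S)-4-benzyl-3-[(2R,4E)-2-[(tert-butyldimethylsilyl)oxy]-7-{(2S)-2,8-dimethyl-6-[(triisopropylsilyl)oxy]-2H-chromen-2-yl}-4-methylhept-4-enoyl]-1,3-oxazolidin-2-one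
Conditions: 22 (2.0 equiv), NaHMDS (1.9 equiv), THF, −78 °C; then 18, −78 to −45 °C
Reagents that add atoms: none
Why: In this oxazolidinone-auxiliary glycolate alkylation the chelated sodium Z-enolate should be attacked by the allylic iodide on the face opposite the C4 benzyl group, which gives the (R) α-silyloxy centre that becomes butenolide C5.

Step 15
Reactants: 23 (4S)-4-benzyl-3-[(2R,4E)-2-[(tert-butyldimethylsilyl)oxy]-7-{(2S)-2,8-dimethyl-6-[(triisopropylsilyl)oxy]-2H-chromen-2-yl}-4-methylhept-4-enoyl]-1,3-oxazolidin-2-one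
Product: 24 (2R,4E)-2-[(tert-butyldimethylsilyl)oxy]-7-{(2S)-2,8-dimethyl-6-[(triisopropylsilyl)oxy]-2H-chromen-2-yl}-4-methylhept-4-en-1-ol
Conditions: LiBH4, H2O (1 equiv), Et2O, 0 °C
Reagents that add atoms: none
Why: Borohydride reduction of the exocyclic imide carbonyl releases the auxiliary and gives the primary alcohol without touching the α-stereocentre or either silyl ether.

Step 16
Reactants: 24 (2R,4E)-2-[(tert-butyldimethylsilyl)oxy]-7-{(2S)-2,8-dimethyl-6-[(triisopropylsilyl)oxy]-2H-chromen-2-yl}-4-methylhept-4-en-1-ol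
Product: 25 (2R,4E)-2-[(tert-butyldimethylsilyl)oxy]-7-{(2S)-2,8-dimethyl-6-[(triisopropylsilyl)oxy]-2H-chromen-2-yl}-4-methylhept-4-enal
Conditions: Dess–Martin periodinane, pyridine, CH2Cl2, 0 °C to rt; used crude
Reagents that add atoms: none
Why: Dess–Martin oxidation under buffered, near-neutral conditions should give the α-silyloxy aldehyde without epimerisation.

Step 17
Reactants: 26 methyl bis(2,2,2-trifluoroethyl)phosphonoacetate; 27 5-bromo-2-methylpent-2-ene
Product: 28 methyl 2-[bis(2,2,2-trifluoroethoxy)phosphoryl]-6-methylhept-5-enoate (racemic)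
Conditions: NaH, DMF, 0 °C; then 27, NaI (cat.), 50 °C; 26 in excess
Reagents that add atoms: none
Why: SN2 C-alkylation of the stabilised phosphonoacetate anion by the primary homoallylic bromide, with iodide catalysis and excess phosphonate to suppress dialkylation, should give the α-substituted olefination reagent.

Step 18
Reactants: 25 (2R,4E)-2-[(tert-butyldimethylsilyl)oxy]-7-{(2S)-2,8-dimethyl-6-[(triisopropylsilyl)oxy]-2H-chromen-2-yl}-4-methylhept-4-enal; 28 methyl 2-[bis(2,2,2-trifluoroethoxy)phosphoryl]-6-methylhept-5-enoate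
Product: 29 methyl (2Z,4R,6E)-4-[(tert-butyldimethylsilyl)oxy]-9-{(2S)-2,8-dimethyl-6-[(triisopropylsilyl)oxy]-2H-chromen-2-yl}-6-methyl-2-(4-methylpent-3-en-1-yl)nona-2,6-dienoate
Conditions: 28 (1.5 equiv), KHMDS, 18-crown-6, THF, −78 °C; then 25
Reagents that add atoms: none
Why: In the Still–Gennari olefination the electron-poor trifluoroethyl phosphonate with a crown-separated potassium counter-ion eliminates under kinetic control to the Z-enoate, which places the ester cis to the oxygen-bearing C4.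

Step 19
Reactants: 29 methyl (2Z,4R,6E)-4-[(tert-butyldimethylsilyl)oxy]-9-{(2S)-2,8-dimethyl-6-[(triisopropylsilyl)oxy]-2H-chromen-2-yl}-6-methyl-2-(4-methylpent-3-en-1-yl)nona-2,6-dienoate
Product: 31 tuberatolide B, via seco hydroxy ester 30 (not isolated)
Conditions: TBAF (3 equiv), AcOH (3 equiv), THF, 0 °C to rt
Reagents that add atoms: none
Why: Fluoride-mediated desilylation removes both silyl ethers, the freed C4 hydroxyl held cis to the ester lactonises spontaneously (5-exo-trig transesterification with loss of methanol), and the acetic acid buffer guards the butenolide γ-centre against base-induced epimerisation.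

**Compound list**

1 | geranyl acetate | CC(C)=CCC/C(C)=C/COC(C)=O | starting material
2 | (2E,6E)-8-hydroxy-3,7-dimethylocta-2,6-dien-1-yl acetate | OC/C(C)=C/CC/C(C)=C/COC(C)=O | intermediate
3 | (2E,6E)-8-[(tert-butyldimethylsilyl)oxy]-3,7-dimethylocta-2,6-dien-1-yl acetate | CC(C)(C)[Si](C)(C)OC/C(C)=C/CC/C(C)=C/COC(C)=O | intermediate
4 | (2E,6E)-8-[(tert-butyldimethylsilyl)oxy]-3,7-dimethylocta-2,6-dien-1-ol | CC(C)(C)[Si](C)(C)OC/C(C)=C/CC/C(C)=C/CO | intermediate
5 | [(2S,3S)-3-{(3E)-5-[(tert-butyldimethylsilyl)oxy]-4-methylpent-3-en-1-yl}-3-methyloxiran-2-yl]methanol | CC(C)(C)[Si](C)(C)OC/C(C)=C/CC[C@]1(C)O[C@H]1CO | intermediate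
6 | tert-butyl{[(2E)-5-[(2S,3R)-3-(chloromethyl)-2-methyloxiran-2-yl]-2-methylpent-2-en-1-yl]oxy}dimethylsilane | CC(C)(C)[Si](C)(C)OC/C(C)=C/CC[C@]1(C)O[C@H]1CCl | intermediate
7 | (3S,6E)-8-[(tert-butyldimethylsilyl)oxy]-3,7-dimethyloct-6-en-1-yn-3-ol | CC(C)(C)[Si](C)(C)OC/C(C)=C/CC[C@](C)(O)C#C | intermediate
8 | pinacolborane | CC1(C)OBOC1(C)C | starting material
9 | trimethylsilyl ether of 7 | CC(C)(C)[Si](C)(C)OC/C(C)=C/CC[C@](C)(O[Si](C)(C)C)C#C | intermediate (not isolated)
10 | (Z)-alkenyl pinacol boronate, trimethylsilyl ether | CC(C)(C)[Si](C)(C)OC/C(C)=C/CC[C@](C)(O[Si](C)(C)C)/C=C\B1OC(C)(C)C(C)(C)O1 | intermediate (not isolated)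
11 | (5S)-5-{(3E)-5-[(tert-butyldimethylsilyl)oxy]-4-methylpent-3-en-1-yl}-5-methyl-1,2-oxaborol-2(5H)-ol | CC(C)(C)[Si](C)(C)OC/C(C)=C/CC[C@@]1(C)C=CB(O)O1 | intermediate
12 | 3-bromo-5-methylphenol | Cc1cc(O)cc(Br)c1 | starting material
13 | 3-bromo-4-chloro-5-methylphenol | Cc1cc(O)cc(Br)c1Cl | intermediate
14 | (3-bromo-4-chloro-5-methylphenoxy)triisopropylsilane | Cc1cc(O[Si](C(C)C)(C(C)C)C(C)C)cc(Br)c1Cl | intermediate
15 | (1Z,3S,6E)-8-[(tert-butyldimethylsilyl)oxy]-1-{2-chloro-3-methyl-5-[(triisopropylsilyl)oxy]phenyl}-3,7-dimethylocta-1,6-dien-3-ol | CC(C)(C)[Si](C)(C)OC/C(C)=C/CC[C@@](O)(C)/C=C\c1cc(O[Si](C(C)C)(C(C)C)C(C)C)cc(C)c1Cl | intermediate (not isolated)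
16 | tert-butyl{[(2E)-5-{(2S)-2,8-dimethyl-6-[(triisopropylsilyl)oxy]-2H-chromen-2-yl}-2-methylpent-2-en-1-yl]oxy}dimethylsilane | CC(C)(C)[Si](C)(C)OC/C(C)=C/CC[C@@]1(C)C=Cc2cc(O[Si](C(C)C)(C(C)C)C(C)C)cc(C)c2O1 | intermediate
17 | (2E)-5-{(2S)-2,8-dimethyl-6-[(triisopropylsilyl)oxy]-2H-chromen-2-yl}-2-methylpent-2-en-1-ol | OC/C(C)=C/CC[C@@]1(C)C=Cc2cc(O[Si](C(C)C)(C(C)C)C(C)C)cc(C)c2O1 | intermediate
18 | {[(2S)-2-[(3E)-5-iodo-4-methylpent-3-en-1-yl]-2,8-dimethyl-2H-chromen-6-yl]oxy}triisopropylsilane | IC/C(C)=C/CC[C@@]1(C)C=Cc2cc(O[Si](C(C)C)(C(C)C)C(C)C)cc(C)c2O1 | intermediate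
19 | (S)-4-benzyl-1,3-oxazolidin-2-one | O=C1N[C@@H](Cc2ccccc2)CO1 | starting material
20 | [(tert-butyldimethylsilyl)oxy]acetic acid | CC(C)(C)[Si](C)(C)OCC(O)=O | starting material
21 | [(tert-butyldimethylsilyl)oxy]acetic pivalic anhydride | CC(C)(C)[Si](C)(C)OCC(=O)OC(=O)C(C)(C)C | intermediate (not isolated)
22 | (4S)-4-benzyl-3-{[(tert-butyldimethylsilyl)oxy]acetyl}-1,3-oxazolidin-2-one | CC(C)(C)[Si](C)(C)OCC(=O)N1[C@@H](Cc2ccccc2)COC1=O | intermediate
23 | (4S)-4-benzyl-3-[(2R,4E)-2-[(tert-butyldimethylsilyl)oxy]-7-{(2S)-2,8-dimethyl-6-[(triisopropylsilyl)oxy]-2H-chromen-2-yl}-4-methylhept-4-enoyl]-1,3-oxazolidin-2-one | O=C(N1[C@@H](Cc2ccccc2)COC1=O)[C@H](O[Si](C)(C)C(C)(C)C)C/C(C)=C/CC[C@@]1(C)C=Cc2cc(O[Si](C(C)C)(C(C)C)C(C)C)cc(C)c2O1 | intermediate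
24 | (2R,4E)-2-[(tert-butyldimethylsilyl)oxy]-7-{(2S)-2,8-dimethyl-6-[(triisopropylsilyl)oxy]-2H-chromen-2-yl}-4-methylhept-4-en-1-ol | OC[C@H](O[Si](C)(C)C(C)(C)C)C/C(C)=C/CC[C@@]1(C)C=Cc2cc(O[Si](C(C)C)(C(C)C)C(C)C)cc(C)c2O1 | intermediate
25 | (2R,4E)-2-[(tert-butyldimethylsilyl)oxy]-7-{(2S)-2,8-dimethyl-6-[(triisopropylsilyl)oxy]-2H-chromen-2-yl}-4-methylhept-4-enal | O=C[C@H](O[Si](C)(C)C(C)(C)C)C/C(C)=C/CC[C@@]1(C)C=Cc2cc(O[Si](C(C)C)(C(C)C)C(C)C)cc(C)c2O1 | intermediate
26 | methyl bis(2,2,2-trifluoroethyl)phosphonoacetate | COC(=O)CP(=O)(OCC(F)(F)F)OCC(F)(F)F | starting material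
27 | 5-bromo-2-methylpent-2-ene | CC(C)=CCCBr | starting material
28 | methyl 2-[bis(2,2,2-trifluoroethoxy)phosphoryl]-6-methylhept-5-enoate (racemic) | COC(=O)C(CCC=C(C)C)P(=O)(OCC(F)(F)F)OCC(F)(F)F | intermediate
29 | methyl (2Z,4R,6E)-4-[(tert-butyldimethylsilyl)oxy]-9-{(2S)-2,8-dimethyl-6-[(triisopropylsilyl)oxy]-2H-chromen-2-yl}-6-methyl-2-(4-methylpent-3-en-1-yl)nona-2,6-dienoate | COC(=O)/C(CCC=C(C)C)=C\[C@H](O[Si](C)(C)C(C)(C)C)C/C(C)=C/CC[C@@]1(C)C=Cc2cc(O[Si](C(C)C)(C(C)C)C(C)C)cc(C)c2O1 | intermediate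
30 | methyl (2Z,4R,6E)-4-hydroxy-9-[(2S)-6-hydroxy-2,8-dimethyl-2H-chromen-2-yl]-6-methyl-2-(4-methylpent-3-en-1-yl)nona-2,6-dienoate | COC(=O)/C(CCC=C(C)C)=C\[C@H](O)C/C(C)=C/CC[C@@]1(C)C=Cc2cc(O)cc(C)c2O1 | intermediate (not isolated)
31 | tuberatolide B, (5R)-5-{(2E)-5-[(2S)-6-hydroxy-2,8-dimethyl-2H-chromen-2-yl]-2-methylpent-2-en-1-yl}-3-(4-methylpent-3-en-1-yl)furan-2(5H)-one | CC(C)=CCCC1=C[C@@H](C/C(C)=C/CC[C@@]2(C)C=Cc3cc(O)cc(C)c3O2)OC1=O | target

**Step count and risk**

Total steps: 19. Longest linear sequence: 15 steps (steps 1–7, 10–12, 14–16, 18 and 19).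

Steps most likely to fail:

1. Step 10. The second event may lag behind the first: oxidative addition into the di-ortho-substituted, electron-rich C–Cl bond can stall at intermediate 15, or the boronic half-ester can be lost by protodeboronation before it transmetalates. The fallback is boron-free and decouples the two bond formations. It sets out from 7 and 14: Sonogashira coupling at the C–Br bond (PdCl2(PPh3)2, CuI, Et3N, 60 °C) should give the aryl alkynyl carbinol F1. Lindlar semi-hydrogenation (H2, Pd/CaCO3 poisoned with Pb(OAc)2, quinoline, EtOAc) should then give the Z-alkene, which is compound 15, now isolated and purified. The pyran ring is closed in a separate run by intramolecular aryl etherification with a stronger base (Pd(OAc)2, tBuXPhos, Cs2CO3, toluene, 100 °C), which returns to the route at 16.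

2. Step 7. Incomplete silylation may leave free hydroxyl that consumes borane and disturbs the catalyst, or the Z-boronate may isomerise to the E isomer, which cannot close the five-membered ring. The fallback is stoichiometric and fixes the geometry by a syn reduction. It sets out from 7: iodination of the terminal alkyne (N-iodosuccinimide, AgNO3 cat., acetone, dark) should give the iodoalkyne F2. Diimide reduction (2-nitrobenzenesulfonyl hydrazide, Et3N, THF/i-PrOH) should give the (Z)-iodoalkene F3. Deprotonation and iodine–lithium exchange (n-BuLi 1 equiv, then t-BuLi 2 equiv, Et2O, −78 °C), trapping with B(OiPr)3 and mild aqueous acid should give the cyclic half-ester, which returns to the route at 11.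

3. Step 14. The silyloxy enolate may decompose, or shift its silyl group from oxygen to oxygen, faster than it is alkylated by the hindered iodide, so conversion may be low. The fallback uses an ether-type glycolate and then exchanges the protecting group. The allyl ether analogue of 22, imide F4 (from 19 and allyloxyacetic acid as in step 13), is alkylated with 18 under the conditions of step 14 to give the allyl ether imide F5. Ruthenium-catalysed deallylation ([CpRu(MeCN)3]PF6, quinaldic acid, MeOH, 30 °C) should free the α-hydroxy imide F6. Silylation (TBSOTf, 2,6-lutidine, CH2Cl2, −78 °C) returns to the route at 23.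

Further compounds
F1 | step 10 | (3S,6E)-8-[(tert-butyldimethylsilyl)oxy]-1-{2-chloro-3-methyl-5-[(triisopropylsilyl)oxy]phenyl}-3,7-dimethyloct-6-en-1-yn-3-ol | CC(C)(C)[Si](C)(C)OC/C(C)=C/CC[C@](C)(O)C#Cc1cc(O[Si](C(C)C)(C(C)C)C(C)C)cc(C)c1Cl
F2 | step 7 | (3S,6E)-8-[(tert-butyldimethylsilyl)oxy]-1-iodo-3,7-dimethyloct-6-en-1-yn-3-ol | CC(C)(C)[Si](C)(C)OC/C(C)=C/CC[C@](C)(O)C#CI
F3 | step 7 | (1Z,3S,6E)-8-[(tert-butyldimethylsilyl)oxy]-1-iodo-3,7-dimethylocta-1,6-dien-3-ol | CC(C)(C)[Si](C)(C)OC/C(C)=C/CC[C@](C)(O)/C=C\I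
F4 | step 14 | (4S)-3-[(allyloxy)acetyl]-4-benzyl-1,3-oxazolidin-2-one | C=CCOCC(=O)N1[C@@H](Cc2ccccc2)COC1=O
F5 | step 14 | (4S)-3-[(2R,4E)-2-(allyloxy)-7-{(2S)-2,8-dimethyl-6-[(triisopropylsilyl)oxy]-2H-chromen-2-yl}-4-methylhept-4-enoyl]-4-benzyl-1,3-oxazolidin-2-one | O=C(N1[C@@H](Cc2ccccc2)COC1=O)[C@H](OCC=C)C/C(C)=C/CC[C@@]1(C)C=Cc2cc(O[Si](C(C)C)(C(C)C)C(C)C)cc(C)c2O1
F6 | step 14 | (4S)-4-benzyl-3-[(2R,4E)-7-{(2S)-2,8-dimethyl-6-[(triisopropylsilyl)oxy]-2H-chromen-2-yl}-2-hydroxy-4-methylhept-4-enoyl]-1,3-oxazolidin-2-one | O=C(N1[C@@H](Cc2ccccc2)COC1=O)[C@H](O)C/C(C)=C/CC[C@@]1(C)C=Cc2cc(O[Si](C(C)C)(C(C)C)C(C)C)cc(C)c2O1
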